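**Retrosynthetic overview**

- The target is reached from spiro-dithiane 16 by dithioketal hydrolysis, oxidation of the 2,4,5-trimethoxyphenyl ring B to the methoxy-1,4-benzoquinone, and removal of the C5 benzyl group, in that order.
- 16 comes from one enantioselective cationic (4+2) annulation: an aryloxycarbenium ion from racemic α-aryloxybenzyl pivalate 10 plus 2-methylene-1,3-dithiane 13 forms C2–C3 and C4–C4a and closes ring C, the only ring built (rings A and B start as arenes).
- The structural feature used: C2 is an O,C-acetal-level carbon between O1 and electron-rich ring B, and C4a is the single unsubstituted carbon of ring A, ortho to O1 and to the C5 oxygen and para to the C7 methoxy group; C4 arrives at the ketone level as a dithioketal.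
- 10 comes from ring A phenol 6 and the α-chloro pivalate 8 of 2,4,5-trimethoxybenzaldehyde. A carboxylate is the leaving group because a methyl aryl acetal would ionise by losing the phenol, the better nucleofuge, and give a methoxycarbenium ion that no longer carries ring A.
- 6 comes from methyl 2,4,6-trihydroxybenzoate by C-dimethylation, 4-O-methylation, hydrogen-bond-limited monobenzylation and saponification/decarboxylation; the ester carbon holds the place of C4a–H.

Key step: step 8

Assumption: the sense of induction of a given IDPi enantiomer on this ion pair cannot be predicted, so the catalyst enantiomer is taken to be the one that gives 2S; both are equally accessible from (R)- or (S)-BINOL.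

**Route**

Step 1
Reactants: 1 methyl 2,4,6-trihydroxybenzoate
Product: 2 methyl 2,4,6-trihydroxy-3,5-dimethylbenzoate
Conditions: MeI (2.2 equiv), NaOMe, MeOH, 0 °C to rt
Reagents that add atoms: iodomethane, CI
Why: C-methylation of a phloroglucinol phenoxide, which reacts as a vinylogous enolate at its two free ring carbons while the ester blocks the third, should give the 3,5-dimethyl compound when MeI is limited to about two equivalents to restrain dearomatising over-methylation.

Step 2
Reactants: 2 methyl 2,4,6-trihydroxy-3,5-dimethylbenzoate
Product: 3 methyl 2,6-dihydroxy-4-methoxy-3,5-dimethylbenzoate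
Conditions: Me2SO4 (1.0 equiv), K2CO3, acetone, rt
Reagents that add atoms: dimethyl sulfate, COS(=O)(=O)OC
Why: Williamson O-methylation should occur at the 4-OH, the only hydroxyl not hydrogen-bonded to the ester carbonyl and the most acidic one (para to the ester), so one equivalent of a hard methylating agent should stop at the mono-ether.

Step 3
Reactants: 3 methyl 2,6-dihydroxy-4-methoxy-3,5-dimethylbenzoate
Product: 4 methyl 2-(benzyloxy)-6-hydroxy-4-methoxy-3,5-dimethylbenzoate
Conditions: BnBr (1.05 equiv), K2CO3, DMF, 50 °C
Reagents that add atoms: benzyl bromide, BrCc1ccccc1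
Why: Williamson benzylation of one of two equivalent hydroxyls should be self-limiting, because after the first alkylation the remaining hydroxyl is held in a strong hydrogen bond to the ester carbonyl and is flanked on both sides.

Step 4
Reactants: 4 methyl 2-(benzyloxy)-6-hydroxy-4-methoxy-3,5-dimethylbenzoate
Product: 6 5-(benzyloxy)-3-methoxy-2,4-dimethylphenol, via carboxylic acid 5 (not isolated)
Conditions: KOH, DMSO–H2O, 110 °C; then aq. HCl, 60 °C
Reagents that add atoms: none
Why: Saponification of the hindered salicylate followed by acid-promoted protodecarboxylation (ipso protonation of the electron-rich 2-hydroxy-4,6-dialkoxybenzoic acid) should remove the ester carbon and leave C–H at the future C4a, with benzyl and methyl ethers stable to both stages.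

Step 5
Reactants: 7 2,4,5-trimethoxybenzaldehyde
Product: 8 chloro(2,4,5-trimethoxyphenyl)methyl pivalate (racemic, moisture-sensitive, used as its solution)
Conditions: PivCl (0.95 equiv), ZnCl2 (2 mol%), CH2Cl2, 0 °C to rt
Reagents that add atoms: pivaloyl chloride, CC(C)(C)C(Cl)=O
Why: ZnCl2-catalysed addition of an acyl chloride across an aldehyde C=O is the standard route to α-chloroalkyl and α-chlorobenzyl esters, and a slight deficit of PivCl keeps free acyl chloride out of the next step.

Step 6
Reactants: 6 5-(benzyloxy)-3-methoxy-2,4-dimethylphenol; 8 chloro(2,4,5-trimethoxyphenyl)methyl pivalate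
Product: 10 [5-(benzyloxy)-3-methoxy-2,4-dimethylphenoxy](2,4,5-trimethoxyphenyl)methyl pivalate (racemic), via sodium phenoxide 9 (not isolated)
Conditions: NaH, THF, 0 °C; then 8 (CH2Cl2 solution), −40 to 0 °C; filtration through Et3N-deactivated silica
Reagents that add atoms: none
Why: O-alkylation of a phenoxide by an α-chloroalkyl ester (the Williamson-type substitution used to make pivaloyloxymethyl aryl ethers from chloromethyl pivalate) should proceed here in an SN1-like way through the strongly stabilised benzylic cation, the hindered pivaloyl carbonyl discouraging acyl transfer to the phenoxide.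

Step 7
Reactants: 11 2-(trimethylsilyl)-1,3-dithiane
Product: 13 2-methylene-1,3-dithiane, via lithiated silyldithiane 12 (not isolated)
Conditions: n-BuLi, THF, −30 °C; (CH2O)n, −78 °C to rt; distilled and stored over K2CO3
Reagents that add atoms: formaldehyde (from paraformaldehyde), C=O
Why: Peterson olefination: the lithiated silyldithiane adds to formaldehyde and the β-silyl alkoxide eliminates LiOSiMe3 spontaneously to give the ketene dithioacetal.

Step 8
Reactants: 10 [5-(benzyloxy)-3-methoxy-2,4-dimethylphenoxy](2,4,5-trimethoxyphenyl)methyl pivalate; 13 2-methylene-1,3-dithiane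
Product: 16 (2S)-5-(benzyloxy)-7-methoxy-6,8-dimethyl-2-(2,4,5-trimethoxyphenyl)chroman-4-one 1,3-dithiane ketal (spiro-dithiane at C4), via aryloxycarbenium ion 14 (not isolated), via dithianylium ion 15 (not isolated)
Conditions: chiral BINOL-derived imidodiphosphorimidate (IDPi) Brønsted acid with 3,3'-aryl and N-triflyl groups (5 mol%), CH2Cl2, −78 °C, slow addition of 13 (1.5 equiv); Et3N quench at −78 °C
Reagents that add atoms: none
Why: Proposed new method: the confined strong acid protonates the pivalate carbonyl of 10 and expels pivalic acid to give the planar aryloxycarbenium ion 14 as a contact ion pair with the chiral IDPi anion, the CH2 terminus of 13 adds to C2 (C2–C3 bond), and the resulting 1,3-dithian-2-ylium ion 15 alkylates C4a (C4–C4a bond), rearomatisation returning the proton to the catalyst. The closest known reactions are the racemic Lewis-acid oxa-Povarov annulation of aryloxycarbenium ions with alkenes and chiral-counter-anion-controlled additions of π-nucleophiles to oxocarbenium ions released from O-acyl acetals. Ring C is closed by an intramolecular Friedel–Crafts alkylation in which the C4a–C8a arene bond lies inside the new six-membered ring (6-endo with respect to the arene, exo with respect to the C=S+ bond). The C2 stereocentre is set in the first C–C bond formation by the chiral counter-anion, which shields one face of the carbenium carbon, and both enantiomers of 10 converge on the same achiral cation, so the racemic precursor is used in full. Site selectivity of the closure is secured by the substrate, since C4a is the only unsubstituted carbon of ring A and is activated by O1, the C5 benzyloxy group and the C7 methoxy group, and chemoselectivity of the ionisation is secured by the carboxylate leaving group, which departs far more readily than the aryloxide and cannot give a competing alkoxycarbenium ion. Slow addition of 13 at −78 °C is meant to keep its direct protonation by the catalyst slower than the trapping of 14.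

Step 9
Reactants: 16 (2S)-5-(benzyloxy)-7-methoxy-6,8-dimethyl-2-(2,4,5-trimethoxyphenyl)chroman-4-one 1,3-dithiane ketal
Product: 17 (2S)-5-(benzyloxy)-7-methoxy-6,8-dimethyl-2-(2,4,5-trimethoxyphenyl)chroman-4-one
Conditions: MeI (excess), CaCO3, MeCN–H2O (4:1), 45 °C
Reagents that add atoms: water, O
Why: Dithioketal hydrolysis by S-alkylation, in which S-methylation makes sulfur a leaving group and water captures the ring-A-stabilised thionium ion, should free the C4 ketone while the CaCO3 buffer keeps the medium near neutral so that C2 is not opened by retro-oxa-Michael reaction or acid ionisation.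

Step 10
Reactants: 17 (2S)-5-(benzyloxy)-7-methoxy-6,8-dimethyl-2-(2,4,5-trimethoxyphenyl)chroman-4-one
Product: 18 2-[(2S)-5-(benzyloxy)-7-methoxy-6,8-dimethyl-4-oxochroman-2-yl]-5-methoxycyclohexa-2,5-diene-1,4-dione
Conditions: (NH4)2Ce(NO3)6 (2.5 equiv), MeCN–H2O, 0 °C, short reaction time
Reagents that add atoms: water, O
Why: Oxidative demethylation of a para-dimethoxyarene by tetravalent cerium should convert ring B, the most electron-rich arene, through its radical cation and attack of water at the C2' and C5' methoxy-bearing carbons into the 2-methoxy-1,4-benzoquinone, leaving the acyl-deactivated ring A, the benzyl ether and C2 untouched.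

Step 11
Reactants: 18 2-[(2S)-5-(benzyloxy)-7-methoxy-6,8-dimethyl-4-oxochroman-2-yl]-5-methoxycyclohexa-2,5-diene-1,4-dione
Product: 20 2-[(2S)-5-hydroxy-7-methoxy-6,8-dimethyl-4-oxochroman-2-yl]-5-methoxycyclohexa-2,5-diene-1,4-dione (target), via dichloroboryl ether 19 (not isolated)
Conditions: BCl3 (1.5 equiv), CH2Cl2, −78 °C; pH 7 buffer work-up
Reagents that add atoms: none
Why: Chelation-assisted Lewis acid ether cleavage, in which BCl3 bridges the C4 carbonyl and the C5 ether oxygen and chloride removes the benzyl group at −78 °C, should spare the quinone and C7 methoxy groups that lack such a six-membered chelate, and with ring B now electron-poor the C2–O1 bond should not ionise, so the stereocentre is kept.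

**Compound list**

1 | methyl 2,4,6-trihydroxybenzoate | COC(=O)c1c(O)cc(O)cc1O | starting material
2 | methyl 2,4,6-trihydroxy-3,5-dimethylbenzoate | COC(=O)c1c(O)c(C)c(O)c(C)c1O | intermediate
3 | methyl 2,6-dihydroxy-4-methoxy-3,5-dimethylbenzoate | COC(=O)c1c(O)c(C)c(OC)c(C)c1O | intermediate
4 | methyl 2-(benzyloxy)-6-hydroxy-4-methoxy-3,5-dimethylbenzoate | COC(=O)c1c(O)c(C)c(OC)c(C)c1OCc1ccccc1 | intermediate
5 | 2-(benzyloxy)-6-hydroxy-4-methoxy-3,5-dimethylbenzoic acid | OC(=O)c1c(O)c(C)c(OC)c(C)c1OCc1ccccc1 | intermediate
6 | 5-(benzyloxy)-3-methoxy-2,4-dimethylphenol | Oc1cc(OCc2ccccc2)c(C)c(OC)c1C | intermediate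
7 | 2,4,5-trimethoxybenzaldehyde | COc1cc(OC)c(C=O)cc1OC | starting material
8 | chloro(2,4,5-trimethoxyphenyl)methyl pivalate (racemic) | CC(C)(C)C(=O)OC(Cl)c1cc(OC)c(OC)cc1OC | intermediate
9 | sodium 5-(benzyloxy)-3-methoxy-2,4-dimethylphenolate | [Na+].[O-]c1cc(OCc2ccccc2)c(C)c(OC)c1C | intermediate
10 | [5-(benzyloxy)-3-methoxy-2,4-dimethylphenoxy](2,4,5-trimethoxyphenyl)methyl pivalate (racemic) | CC(C)(C)C(=O)OC(Oc1cc(OCc2ccccc2)c(C)c(OC)c1C)c1cc(OC)c(OC)cc1OC | intermediate
11 | 2-(trimethylsilyl)-1,3-dithiane | C[Si](C)(C)C1SCCCS1 | starting material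
12 | 2-lithio-2-(trimethylsilyl)-1,3-dithiane | [Li]C1([Si](C)(C)C)SCCCS1 | intermediate
13 | 2-methylene-1,3-dithiane | C=C1SCCCS1 | intermediate
14 | [5-(benzyloxy)-3-methoxy-2,4-dimethylphenyl](2,4,5-trimethoxybenzylidene)oxonium, the aryloxycarbenium ion paired with the IDPi anion | COc1cc(OC)c(cc1OC)C=[O+]c1cc(OCc2ccccc2)c(C)c(OC)c1C | intermediate
15 | 2-[(2S)-2-[5-(benzyloxy)-3-methoxy-2,4-dimethylphenoxy]-2-(2,4,5-trimethoxyphenyl)ethyl]-1,3-dithian-2-ylium, paired with the IDPi anion | COc1cc(OC)c(cc1OC)[C@@H](Oc1cc(OCc2ccccc2)c(C)c(OC)c1C)CC1=[S+]CCCS1 | intermediate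
16 | (2S)-5-(benzyloxy)-7-methoxy-6,8-dimethyl-2-(2,4,5-trimethoxyphenyl)chroman-4-one 1,3-dithiane ketal (spiro-dithiane at C4) | COc1cc(OC)c(cc1OC)[C@@H]2CC3(SCCCS3)c4c(OCc5ccccc5)c(C)c(OC)c(C)c4O2 | intermediate
17 | (2S)-5-(benzyloxy)-7-methoxy-6,8-dimethyl-2-(2,4,5-trimethoxyphenyl)chroman-4-one | COc1cc(OC)c(cc1OC)[C@@H]2CC(=O)c3c(OCc4ccccc4)c(C)c(OC)c(C)c3O2 | intermediate
18 | 2-[(2S)-5-(benzyloxy)-7-methoxy-6,8-dimethyl-4-oxochroman-2-yl]-5-methoxycyclohexa-2,5-diene-1,4-dione | COC1=CC(=O)C([C@@H]2CC(=O)c3c(OCc4ccccc4)c(C)c(OC)c(C)c3O2)=CC1=O | intermediate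
19 | dichloroboryl ether of the target at the C5 oxygen | COC1=CC(=O)C([C@@H]2CC(=O)c3c(OB(Cl)Cl)c(C)c(OC)c(C)c3O2)=CC1=O | intermediate
20 | 2-[(2S)-5-hydroxy-7-methoxy-6,8-dimethyl-4-oxochroman-2-yl]-5-methoxycyclohexa-2,5-diene-1,4-dione | COC1=CC(=O)C([C@@H]2CC(=O)c3c(O)c(C)c(OC)c(C)c3O2)=CC1=O | target

**Step count**

Total steps: 11. Longest linear sequence: 9 (steps 1, 2, 3, 4, 6, 8, 9, 10, 11).

**Steps most likely to fail**

1. Step 8 (proposed new method). The likely failure processes are:
   - protonation and cationic oligomerisation of the ketene dithioacetal by the catalyst before the carbenium ion is trapped;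
   - weak enantiofacial discrimination in the ion pair;
   - proton loss from the C4 cation faster than the crowded Friedel–Crafts closure next to the C5 benzyloxy group, followed by acid loss of the phenol;
   - acid re-ionisation of the C2–O1 bond of the product, eroding the enantiomeric purity.

   The fallback uses known chemistry, sets out from phenol 6 and returns at flavanone 17, bypassing 10 and 16. Friedel–Crafts C-acetylation of 6 at its only free ring carbon (Ac2O, BF3·OEt2) would give 1-[2-(benzyloxy)-6-hydroxy-4-methoxy-3,5-dimethylphenyl]ethanone F1. Condensation with N,N-dimethylformamide dimethyl acetal would give the enaminone (E)-1-[2-(benzyloxy)-6-hydroxy-4-methoxy-3,5-dimethylphenyl]-3-(dimethylamino)prop-2-en-1-one F2, which aqueous HCl would cyclise to 5-(benzyloxy)-7-methoxy-6,8-dimethyl-4H-chromen-4-one F3. Asymmetric conjugate addition of (2,4,5-trimethoxyphenyl)boronic acid to F3, catalysed by Pd(OCOCF3)2 (divalent palladium) with the enantiomer of the t-BuPyOX ligand that leads to 2S, would deliver 17. This reaction type is established for arylboronic acids and chromones.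

2. Step 6. The α-chloro ester may revert to aldehyde and pivaloyl chloride, which would then O-acylate the phenoxide; the phenoxide may be C-alkylated at its free ring carbon; and the labile acyloxy acetal may hydrolyse during isolation. The fallback sets out from phenol 6 and returns at 10. Mitsunobu etherification of 6 with purchased 2,4,5-trimethoxybenzyl alcohol (PPh3, DIAD, THF) would give 1-(benzyloxy)-3-methoxy-2,4-dimethyl-5-[(2,4,5-trimethoxybenzyl)oxy]benzene F4. Hydride abstraction from its doubly activated benzylic CH2 by DDQ in CH2Cl2 containing pivalic acid and 4 Å molecular sieves would generate the aryloxycarbenium ion under non-equilibrating conditions, and pivalate capture would give 10.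

3. Step 11. BCl3 may demethylate the vinylogous-ester methoxy group of the quinone, or chloride may add to the quinone, in competition with the chelation-assisted debenzylation. The fallback sets out from 18 and returns at 20 by a reductive route. Hydrogenolysis (H2, Pd/C, EtOAc) would remove the benzyl group and reduce the quinone, giving (2S)-2-(2,5-dihydroxy-4-methoxyphenyl)-5-hydroxy-7-methoxy-6,8-dimethylchroman-4-one F5. Reoxidation of the hydroquinone with Ag2O in Et2O would give 20.

Further compounds
F1 | step 8 | 1-[2-(benzyloxy)-6-hydroxy-4-methoxy-3,5-dimethylphenyl]ethanone | CC(=O)c1c(O)c(C)c(OC)c(C)c1OCc1ccccc1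
F2 | step 8 | (E)-1-[2-(benzyloxy)-6-hydroxy-4-methoxy-3,5-dimethylphenyl]-3-(dimethylamino)prop-2-en-1-one | CN(C)/C=C/C(=O)c1c(O)c(C)c(OC)c(C)c1OCc1ccccc1
F3 | step 8 | 5-(benzyloxy)-7-methoxy-6,8-dimethyl-4H-chromen-4-one | O=c1ccoc2c(C)c(OC)c(C)c(OCc3ccccc3)c12
F4 | step 6 | 1-(benzyloxy)-3-methoxy-2,4-dimethyl-5-[(2,4,5-trimethoxybenzyl)oxy]benzene | COc1cc(OC)c(cc1OC)COc1cc(OCc2ccccc2)c(C)c(OC)c1C
F5 | step 11 | (2S)-2-(2,5-dihydroxy-4-methoxyphenyl)-5-hydroxy-7-methoxy-6,8-dimethylchroman-4-one | COc1cc(O)c(cc1O)[C@@H]2CC(=O)c3c(O)c(C)c(OC)c(C)c3O2
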